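**Retrosynthetic overview**
1. The cyclopentenone ring C8–C12 with its exocyclic carbon C7 is read as a contracted six-membered ring: the 2-bromo-para-quinol ring C7–C12 of a phenol, in which the C9 carbonyl carbon has moved from C7 to C8.
2. C6–C7 is cut last: Stille coupling of the (Z)-enol triflate 13 of hydroxymethylene ketone 11 with the (E)-alkenylstannane 15 made from methyl hex-5-ynoate.
3. 11 comes from epoxyquinol acetate 9 by a BF3-promoted 1,2-acyl shift; this is the only ring-forming event (the five-membered ring forms from the six-membered one).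
4. 9 comes from phenol 6 by enantioselective para-hydroxylative dearomatisation (sets C12), hydroxyl-directed epoxidation and acetylation.
5. 6 comes from 4-(2-bromoethyl)phenol and hexanal by ortho-bromination, phosphonium salt formation and Z-selective Wittig reaction.

Key step: step 7

Remarks on the chemistry
- Atom numbers are those of the prostanoid skeleton of the target: C1 ester carbon, C5=C6 and C7=C8 alkenes, C9 ketone, C10 (Br), C11, C12 (acetoxy carbon), C13–C20 octenyl chain.
- ArI* is the purchased chiral aryl iodide (R,R)-2,2'-[(2-iodo-1,3-phenylene)bis(oxy)]bis[N-(2,4,6-trimethylphenyl)propanamide], SMILES C[C@@H](Oc1cccc(O[C@H](C)C(=O)Nc2c(C)cc(C)cc2C)c1I)C(=O)Nc1c(C)cc(C)cc1C.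
- Assumption: the sense of induction of this reagent at the remote C12 centre cannot be predicted with confidence. The (R,R) reagent is written; if it proves to favour the mirror image of 7, the (S,S) reagent is used instead.

Step 1
Reactants: 1 4-(2-bromoethyl)phenol
Product: 2 2-bromo-4-(2-bromoethyl)phenol
Conditions: NBS (1.0 equiv), p-TsOH·H2O (10 mol%), MeOH, 0 °C → rt
Reagents that add atoms: N-bromosuccinimide, O=C1CCC(=O)N1Br
Why: Acid-catalysed electrophilic aromatic bromination with NBS goes ortho to the phenolic hydroxyl because the para position is blocked, and one equivalent at low temperature should hold it at the mono-bromide.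

Step 2
Reactants: 2 2-bromo-4-(2-bromoethyl)phenol
Product: 3 [2-(3-bromo-4-hydroxyphenyl)ethyl]triphenylphosphonium bromide
Conditions: PPh3, MeCN, reflux
Reagents that add atoms: triphenylphosphine, c1ccc(cc1)P(c1ccccc1)c1ccccc1
Why: SN2 quaternisation of triphenylphosphine by the primary alkyl bromide (phosphonium salt formation) leaves the aryl bromide and the phenol untouched.

Step 3
Reactants: 3 [2-(3-bromo-4-hydroxyphenyl)ethyl]triphenylphosphonium bromide; 4 hexanal
Product: 6 2-bromo-4-[(2Z)-oct-2-en-1-yl]phenol, via ylide 5 (not isolated)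
Conditions: NaN(SiMe3)2 (2.05 equiv), THF, −78 → 0 °C; 4, −78 °C → rt; 1 M HCl
Reagents that add atoms: none
Why: Wittig olefination with a salt-free, non-stabilised ylide (the phenol rides along as its sodium phenoxide) closes the cis-oxaphosphetane under kinetic control and so should give the Z alkene.

Step 4
Reactants: 6 2-bromo-4-[(2Z)-oct-2-en-1-yl]phenol
Product: 7 (4S)-2-bromo-4-hydroxy-4-[(2Z)-oct-2-en-1-yl]cyclohexa-2,5-dien-1-one
Conditions: ArI* (1.1 equiv), mCPBA (1.0 equiv), AcOH (4 equiv), CH2Cl2, rt, until no peracid remains; then 6, MeCN/H2O 4:1, −20 → 0 °C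
Reagents that add atoms: water, O
Why: Hydroxylative para-dearomatisation of a 2-bromo-4-alkylphenol by a chiral aryl-λ3-iodane (ligand exchange at trivalent iodine, then attack of water at the para carbon as the aryl iodide leaves) is a known reaction type; C12 is set by the lactamide arms, which shield one of the two ring faces made enantiotopic by the ortho bromine, and the peracid is used up before 6 is added so that the Z alkene is not epoxidised.

Step 5
Reactants: 7 (4S)-2-bromo-4-hydroxy-4-[(2Z)-oct-2-en-1-yl]cyclohexa-2,5-dien-1-one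
Product: 8 (1R,5R,6S)-3-bromo-5-hydroxy-5-[(2Z)-oct-2-en-1-yl]-7-oxabicyclo[4.1.0]hept-3-en-2-one (epoxide oxygen and hydroxyl on the same face)
Conditions: tBuOOH (anhydrous, 2 equiv), Ti(OiPr)4 (1.1 equiv), 4 Å MS, CH2Cl2, −20 °C
Reagents that add atoms: tert-butyl hydroperoxide, CC(C)(C)OO
Why: Hydroxyl-directed nucleophilic (Weitz–Scheffer-type) epoxidation: the titanium alkoxide of the C12 hydroxyl carries the tert-butylperoxide and delivers it to C8 on its own face, so C7 and C8 are set syn to the C12 oxygen, while the α-bromo-substituted C10=C11 bond reacts more slowly.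

Step 6
Reactants: 8 (1R,5R,6S)-3-bromo-5-hydroxy-5-[(2Z)-oct-2-en-1-yl]-7-oxabicyclo[4.1.0]hept-3-en-2-one
Product: 9 (1R,5R,6S)-5-(acetyloxy)-3-bromo-5-[(2Z)-oct-2-en-1-yl]-7-oxabicyclo[4.1.0]hept-3-en-2-one (epoxide oxygen syn to the acetate)
Conditions: Ac2O, DMAP, Et3N, CH2Cl2, 0 °C → rt
Reagents that add atoms: acetic anhydride, CC(=O)OC(C)=O
Why: DMAP-catalysed acetylation of the tertiary alcohol with acetic anhydride is standard for this kind of hindered carbinol and touches neither the epoxide nor the stereocentres.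

Step 7
Reactants: 9 (1R,5R,6S)-5-(acetyloxy)-3-bromo-5-[(2Z)-oct-2-en-1-yl]-7-oxabicyclo[4.1.0]hept-3-en-2-one
Product: 11 (4R,5Z)-4-(acetyloxy)-2-bromo-5-(hydroxymethylidene)-4-[(2Z)-oct-2-en-1-yl]cyclopent-2-en-1-one, via keto aldehyde 10 (not isolated)
Conditions: BF3·OEt2 (1.2 equiv), CH2Cl2, −78 → −20 °C; aq. NaHCO3
Reagents that add atoms: none
Why: Proposed new method: BF3 binds the epoxide oxygen, the C8–O bond lengthens (it is β to the C9 ketone, whereas the α-keto C7–O bond resists ionisation), and the C7–C9 ring bond shifts to C8 on the face opposite the departing oxygen while the oxygen left on C7 closes to the aldehyde 10, which enolises to the chelated (Z)-hydroxymethylene ketone 11; this is a semipinacol-type 1,2-acyl shift. The closest known reaction type is the BF3-promoted ring contraction of 2,3-epoxycyclohexanones, 4,4-disubstituted ones included, to 2-formylcyclopentanones, which has not been shown on a cross-conjugated epoxyquinol acetate. The five-membered ring C8–C12 closes by this 1,2-shift (C8–C9 formed, C7–C9 broken; a ring contraction of the six-membered ring, not an exo or endo cyclisation), and C7 is pushed out as the exocyclic carbon. No lasting stereocentre is made: C8 is formed with inversion but becomes trigonal on enolisation, and C12 is not touched. The step needs the acyl shift to outrun the hydride shift from C7 (which would give the 1,2-dione and then an ortho-quinone by loss of acetic acid), capture by fluoride and any shift from C12; the acetate is syn to the epoxide oxygen and cannot reach the back of C8, its carbonyl makes the C12 oxygen a poor donor for a competing shift, and the BF3-bound oxygen on C7 is a strong donor that drives the acyl carbon across at low temperature in a non-nucleophilic solvent.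

Step 8
Reactants: 11 (4R,5Z)-4-(acetyloxy)-2-bromo-5-(hydroxymethylidene)-4-[(2Z)-oct-2-en-1-yl]cyclopent-2-en-1-one
Product: 13 (4R,5Z)-4-(acetyloxy)-2-bromo-4-[(2Z)-oct-2-en-1-yl]-5-{[(trifluoromethanesulfonyl)oxy]methylidene}cyclopent-2-en-1-one, via lithium enolate 12 (not isolated)
Conditions: LiN(SiMe3)2 (1.0 equiv), Et2O, −78 °C; Tf2O (1.05 equiv), −78 → −40 °C
Reagents that add atoms: trifluoromethanesulfonic anhydride, O=S(=O)(OS(=O)(=O)C(F)(F)F)C(F)(F)F
Why: O-Sulfonylation of the chelated lithium enolate of a 2-(hydroxymethylene) ketone (enol triflate formation) occurs at the formyl oxygen, and the lithium bridge between the two oxygens holds that oxygen cis to C9, which should give the Z triflate; exactly one equivalent of base leaves the acetate alone.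

Step 9
Reactants: 14 methyl hex-5-ynoate
Product: 15 methyl (5E)-6-(tributylstannyl)hex-5-enoate
Conditions: Bu3SnH, Pd2(dba)3 (0.5 mol%), Cy3P·HBF4 (2 mol%), iPr2NEt (4 mol%), CH2Cl2, 0 °C
Reagents that add atoms: tributyltin hydride, CCCC[SnH](CCCC)CCCC
Why: Palladium-catalysed hydrostannation is a syn addition, and with a bulky trialkylphosphine on zerovalent palladium the tin goes to the terminal carbon, which should give the E alkenylstannane.

Step 10
Reactants: 13 (4R,5Z)-4-(acetyloxy)-2-bromo-4-[(2Z)-oct-2-en-1-yl]-5-{[(trifluoromethanesulfonyl)oxy]methylidene}cyclopent-2-en-1-one; 15 methyl (5E)-6-(tributylstannyl)hex-5-enoate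
Product: 16 methyl (5E,7Z)-7-[(2R)-2-(acetyloxy)-4-bromo-2-[(2Z)-oct-2-en-1-yl]-5-oxocyclopent-3-en-1-ylidene]hept-5-enoate
Conditions: Pd2(dba)3 (3 mol%), AsPh3 (24 mol%), CuI (10 mol%), NMP, 20 °C, dark
Reagents that add atoms: none
Why: Stille coupling: oxidative addition of zerovalent palladium into the vinylogous acyl triflate should be much faster at room temperature than into the C10–Br bond of the α-bromo enone, and both partners couple with retention, so the 7Z and 5E geometries are carried into the diene.

**Compound list**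
1 | 4-(2-bromoethyl)phenol | Oc1ccc(CCBr)cc1 | starting material
2 | 2-bromo-4-(2-bromoethyl)phenol | Oc1ccc(CCBr)cc1Br | intermediate
3 | [2-(3-bromo-4-hydroxyphenyl)ethyl]triphenylphosphonium bromide | [Br-].Oc1ccc(CC[P+](c2ccccc2)(c2ccccc2)c2ccccc2)cc1Br | intermediate
4 | hexanal | CCCCCC=O | starting material
5 | sodium 2-bromo-4-[2-(triphenyl-λ5-phosphanylidene)ethyl]phenolate (ylide, not isolated) | [Na+].[O-]c1ccc(CC=P(c2ccccc2)(c2ccccc2)c2ccccc2)cc1Br | intermediate
6 | 2-bromo-4-[(2Z)-oct-2-en-1-yl]phenol | CCCCC/C=C\Cc1ccc(O)c(Br)c1 | intermediate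
7 | (4S)-2-bromo-4-hydroxy-4-[(2Z)-oct-2-en-1-yl]cyclohexa-2,5-dien-1-one | CCCCC/C=C\C[C@@]1(O)C=C(Br)C(=O)C=C1 | intermediate
8 | (1R,5R,6S)-3-bromo-5-hydroxy-5-[(2Z)-oct-2-en-1-yl]-7-oxabicyclo[4.1.0]hept-3-en-2-one | CCCCC/C=C\C[C@@]1(O)C=C(Br)C(=O)[C@@H]2O[C@H]12 | intermediate
9 | (1R,5R,6S)-5-(acetyloxy)-3-bromo-5-[(2Z)-oct-2-en-1-yl]-7-oxabicyclo[4.1.0]hept-3-en-2-one | CCCCC/C=C\C[C@@]1(OC(C)=O)C=C(Br)C(=O)[C@@H]2O[C@H]12 | intermediate
10 | (1S,2S)-2-(acetyloxy)-4-bromo-2-[(2Z)-oct-2-en-1-yl]-5-oxocyclopent-3-ene-1-carbaldehyde (keto aldehyde, formyl cis to acetoxy, not isolated) | CCCCC/C=C\C[C@@]1(OC(C)=O)C=C(Br)C(=O)[C@@H]1C=O | intermediate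
11 | (4R,5Z)-4-(acetyloxy)-2-bromo-5-(hydroxymethylidene)-4-[(2Z)-oct-2-en-1-yl]cyclopent-2-en-1-one | CCCCC/C=C\C[C@@]1(OC(C)=O)C=C(Br)C(=O)/C1=C\O | intermediate
12 | lithium (Z)-[(2R)-2-(acetyloxy)-4-bromo-2-[(2Z)-oct-2-en-1-yl]-5-oxocyclopent-3-en-1-ylidene]methanolate (not isolated) | [Li+].CCCCC/C=C\C[C@@]1(OC(C)=O)C=C(Br)C(=O)/C1=C\[O-] | intermediate
13 | (4R,5Z)-4-(acetyloxy)-2-bromo-4-[(2Z)-oct-2-en-1-yl]-5-{[(trifluoromethanesulfonyl)oxy]methylidene}cyclopent-2-en-1-one | CCCCC/C=C\C[C@@]1(OC(C)=O)C=C(Br)C(=O)/C1=C\OS(=O)(=O)C(F)(F)F | intermediate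
14 | methyl hex-5-ynoate | COC(=O)CCCC#C | starting material
15 | methyl (5E)-6-(tributylstannyl)hex-5-enoate | CCCC[Sn](CCCC)(CCCC)/C=C/CCCC(=O)OC | intermediate
16 | methyl (5E,7Z)-7-[(2R)-2-(acetyloxy)-4-bromo-2-[(2Z)-oct-2-en-1-yl]-5-oxocyclopent-3-en-1-ylidene]hept-5-enoate | CCCCC/C=C\C[C@@]1(OC(C)=O)C=C(Br)C(=O)/C1=C\C=C\CCCC(=O)OC | target

**Totals**
Total step count: 10. Longest linear sequence: 9 steps (steps 1–8 and 10, from 4-(2-bromoethyl)phenol).

**Steps most likely to fail**

1. Step 7 (Proposed new method). What may go wrong: ionisation at C8 is slowed by the neighbouring acetoxy-bearing C12, so the hydride shift from C7, capture by fluoride, or a shift of the octenyl carbon from C12 can overtake the acyl migration.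
Fallback (known chemistry; the ring contraction is given up and the hydroxymethylene ketone is built on a preformed five-membered ring). It leaves the six-membered series, so it cannot start from a numbered intermediate: it sets out from two purchased compounds, (2Z)-oct-2-en-1-ol and (4R)-4-[(tert-butyldimethylsilyl)oxy]cyclopent-2-en-1-one, and comes back to the route at 11. The alcohol is turned into (2Z)-1-chlorooct-2-ene F1 (MsCl, LiCl, 2,4,6-collidine, DMF, 0 °C). Its allylbarium reagent (BaI2 reduced with lithium biphenylide, THF, −78 °C) belongs to a reagent class that adds through the α-carbon with retention of the Z geometry. It attacks the enone carbonyl anti to the silyloxy group and should give (1S,4R)-4-[(tert-butyldimethylsilyl)oxy]-1-[(2Z)-oct-2-en-1-yl]cyclopent-2-en-1-ol F2. Bu4NF gives (1S,4R)-1-[(2Z)-oct-2-en-1-yl]cyclopent-2-ene-1,4-diol F3. MnO2 oxidises only the secondary allylic alcohol and gives (4S)-4-hydroxy-4-[(2Z)-oct-2-en-1-yl]cyclopent-2-en-1-one F4, in which C12 has the configuration of the target. Bromine is then brought in without an electrophilic bromine source, which the Z alkene would not survive. Alkaline H2O2 gives (4S)-4-hydroxy-4-[(2Z)-oct-2-en-1-yl]-6-oxabicyclo[3.1.0]hexan-2-one F5 (either epoxide face). Aqueous HBr opens this epoxy ketone at the α-carbon and dehydrates the bromohydrin to (4S)-2-bromo-4-hydroxy-4-[(2Z)-oct-2-en-1-yl]cyclopent-2-en-1-one F6. The dianion of F6 (LiN(SiMe3)2, 2.2 equiv, THF, −78 °C) is formylated with ethyl formate (Claisen condensation) to (4R,5Z)-2-bromo-4-hydroxy-5-(hydroxymethylidene)-4-[(2Z)-oct-2-en-1-yl]cyclopent-2-en-1-one F7. Ac2O/DMAP acetylates both hydroxyls to (Z)-[(2R)-2-(acetyloxy)-4-bromo-2-[(2Z)-oct-2-en-1-yl]-5-oxocyclopent-3-en-1-ylidene]methyl acetate F8, and brief K2CO3 in MeOH at 0 °C removes only the enol acetate to give 11.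

2. Step 4. What may go wrong: poor facial discrimination at the para carbon, which lies far from the only substituent (the ortho bromine) that makes the two faces different, so 7 would form with low enantiomeric purity.
Fallback (resolution instead of asymmetric induction). It sets out from 6 and comes back at 7. Oxidation of 6 with PhI(OAc)2 in MeCN/H2O at 0 °C should give racemic 2-bromo-4-hydroxy-4-[(2Z)-oct-2-en-1-yl]cyclohexa-2,5-dien-1-one F9. Its enantiomers are separated by preparative chromatography on a cellulose-carbamate chiral stationary phase, and the (S) enantiomer is 7; the bromine atom allows the absolute configuration to be assigned by anomalous-dispersion X-ray analysis of a crystalline derivative.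

3. Step 10. What may go wrong: oxidative addition at the C10–Br bond competing with that at the triflate, or Z-to-E isomerisation of the alkenylpalladium intermediate while the slow transfer from tin is awaited.
Fallback (boron in place of tin, with fluoride-assisted transfer). It sets out from 14 and comes back at 16. Hydroboration of 14 with pinacolborane and Cp2Zr(H)Cl (5 mol%) should give methyl (5E)-6-(4,4,5,5-tetramethyl-1,3,2-dioxaborolan-2-yl)hex-5-enoate F10. Suzuki–Miyaura coupling of F10 with 13 (PdCl2(dppf), CsF, THF, 20 °C) then gives 16 without aqueous base, so the acetate and the triflate are not exposed to hydroxide.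

**Further compounds**
F1 | step 7 | (2Z)-1-chlorooct-2-ene | CCCCC/C=C\CCl
F2 | step 7 | (1S,4R)-4-[(tert-butyldimethylsilyl)oxy]-1-[(2Z)-oct-2-en-1-yl]cyclopent-2-en-1-ol | CCCCC/C=C\C[C@@]1(O)C=C[C@H](O[Si](C)(C)C(C)(C)C)C1
F3 | step 7 | (1S,4R)-1-[(2Z)-oct-2-en-1-yl]cyclopent-2-ene-1,4-diol | CCCCC/C=C\C[C@@]1(O)C=C[C@H](O)C1
F4 | step 7 | (4S)-4-hydroxy-4-[(2Z)-oct-2-en-1-yl]cyclopent-2-en-1-one | CCCCC/C=C\C[C@@]1(O)C=CC(=O)C1
F5 | step 7 | (4S)-4-hydroxy-4-[(2Z)-oct-2-en-1-yl]-6-oxabicyclo[3.1.0]hexan-2-one | CCCCC/C=C\C[C@@]1(O)C2OC2C(=O)C1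
F6 | step 7 | (4S)-2-bromo-4-hydroxy-4-[(2Z)-oct-2-en-1-yl]cyclopent-2-en-1-one | CCCCC/C=C\C[C@@]1(O)C=C(Br)C(=O)C1
F7 | step 7 | (4R,5Z)-2-bromo-4-hydroxy-5-(hydroxymethylidene)-4-[(2Z)-oct-2-en-1-yl]cyclopent-2-en-1-one | CCCCC/C=C\C[C@@]1(O)C=C(Br)C(=O)/C1=C\O
F8 | step 7 | (Z)-[(2R)-2-(acetyloxy)-4-bromo-2-[(2Z)-oct-2-en-1-yl]-5-oxocyclopent-3-en-1-ylidene]methyl acetate | CCCCC/C=C\C[C@@]1(OC(C)=O)C=C(Br)C(=O)/C1=C\OC(C)=O
F9 | step 4 | racemic 2-bromo-4-hydroxy-4-[(2Z)-oct-2-en-1-yl]cyclohexa-2,5-dien-1-one | CCCCC/C=C\CC1(O)C=C(Br)C(=O)C=C1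
F10 | step 10 | methyl (5E)-6-(4,4,5,5-tetramethyl-1,3,2-dioxaborolan-2-yl)hex-5-enoate | COC(=O)CCC/C=C/B1OC(C)(C)C(C)(C)O1
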